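**Retrosynthetic overview**
- The dihydropyran ring is the only ring made; it is closed last by an oxa-[4+2] cycloaddition between a methylene o-quinone methide (from phloroisovalerophenone and formaldehyde) and an (E)-styrene carrying the diformylphloroglucinol ring.
- That cycloaddition is run as a three-component cascade under a chiral phosphoric acid, so C-2 and C-3 are set together (trans from the E-alkene, absolute sense from the catalyst).
- The styrene comes from 2,4-diformylphloroglucinol and isovaleraldehyde by condensation to an alkylidene o-quinone methide and its tautomerisation to the vinylphenol.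
- Both aromatic rings are bought as phloroglucinol: one is diformylated (Vilsmeier–Haack), the other C-acylated (Friedel–Crafts).

Assumption: for this untested substrate pair the (R)-enantiomer of the phosphoric acid is taken to give the (2R,3S) product; if the first run gives the mirror image, the (S)-acid is used and nothing else changes.

**Route**

Step 1
Reactants: 1 benzene-1,3,5-triol (phloroglucinol); 2 N,N-dimethylformamide
Product: 4 2,4,6-trihydroxybenzene-1,3-dicarbaldehyde, via bis-iminium dichloride 3 (not isolated)
Conditions: POCl3 (2.2 equiv), DMF (2.2 equiv), EtOAc, 0 °C → rt; then H2O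
Reagents that add atoms: N,N-dimethylformamide 2, CN(C)C=O; water, O
Why: Two-fold Vilsmeier–Haack formylation, in which the chloroiminium ion attacks the very electron-rich ring twice, the third position is deactivated once two iminium groups are in place (3), and aqueous hydrolysis of 3 releases both aldehydes; no stereocentre is formed.

Step 2
Reactants: 4 2,4,6-trihydroxybenzene-1,3-dicarbaldehyde; 5 3-methylbutanal
Product: 8 2,4,6-trihydroxy-5-[(1E)-3-methylbut-1-en-1-yl]benzene-1,3-dicarbaldehyde, via benzylic alcohol adduct 6 (not isolated), via alkylidene o-quinone methide 7 (not isolated)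
Conditions: 5 (3 equiv), NaOAc (1 equiv), AcOH–1,4-dioxane (1:10), 0.02 M, 80 °C, N2
Reagents that add atoms: 3-methylbutanal 5, CC(C)CC=O
Why: Knoevenagel-type hydroxyalkylation of the one free ring carbon of 4 and loss of water give o-quinone methide 7, which, with no trap present and at high dilution, undergoes the intramolecular 1,5-hydrogen shift (o-quinone methide to o-vinylphenol tautomerisation, a carbonyl oxygen being available syn to the γ-CH2 on either side) faster than any bimolecular reaction, the isopropyl group lying anti in the six-membered transition state so that the conjugated (E)-alkene results; no stereocentre remains.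

Step 3
Reactants: 1 benzene-1,3,5-triol (phloroglucinol); 9 3-methylbutanoyl chloride
Product: 10 3-methyl-1-(2,4,6-trihydroxyphenyl)butan-1-one
Conditions: 9 (1.05 equiv), AlCl3 (3.5 equiv), PhNO2–CH2Cl2, 0 → 45 °C; then ice, 2 M HCl
Reagents that add atoms: 3-methylbutanoyl chloride 9, CC(C)CC(Cl)=O
Why: Friedel–Crafts C-acylation of phloroglucinol, which stops after one acyl group because the aluminium-chelated aryl ketone is deactivated; no stereocentre is formed.

Step 4
Reactants: 10 3-methyl-1-(2,4,6-trihydroxyphenyl)butan-1-one; 8 2,4,6-trihydroxy-5-[(1E)-3-methylbut-1-en-1-yl]benzene-1,3-dicarbaldehyde; 11 paraformaldehyde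
Product: 14 5-[(2R,3S)-5,7-dihydroxy-6-(3-methylbutanoyl)-3-(propan-2-yl)-3,4-dihydro-2H-chromen-2-yl]-2,4,6-trihydroxybenzene-1,3-dicarbaldehyde, via hydroxymethyl ketone 12 (not isolated), via methylene o-quinone methide 13 (not isolated)
Conditions: 8 (1.5 equiv), (CH2O)n (0.9 equiv, three portions), (R)-TRIP (10 mol%), 5 Å MS, CHCl3, 0 °C → rt, 48 h
Reagents that add atoms: formaldehyde (as paraformaldehyde) 11, C=O
Why: Proposed new method: a chiral phosphoric acid-catalysed three-component hydroxymethylation/dehydration/oxa-[4+2] (inverse-electron-demand hetero-Diels–Alder) cascade in which the acid turns 10 and formaldehyde into 12 and then into o-quinone methide 13, holds 13 by its unchelated carbonyl (para to the acyl group) and styrene 8 by an ortho-hydroxyl in one hydrogen-bonded assembly, and adds the (E)-alkene suprafacially through one face, so that the CH2 carbon bonds to the isopropyl-bearing alkene carbon, the para-oxygen closes onto the benzylic carbon, and C-2 and C-3 are set together as trans (from the E geometry) and as (2R,3S) (from the catalyst); the closest known reaction type is the phosphoric acid-catalysed enantioselective [4+2] cycloaddition of o-hydroxybenzyl alcohol-derived o-quinone methides with o-hydroxystyrenes, and the racemic parent is the biomimetic phloroglucinol/aldehyde/alkene three-component coupling.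

(R)-TRIP = (R)-3,3′-bis(2,4,6-triisopropylphenyl)-1,1′-binaphthyl-2,2′-diyl hydrogen phosphate.

**Compound list**
1 | benzene-1,3,5-triol (phloroglucinol) | Oc1cc(O)cc(O)c1 | starting material
2 | N,N-dimethylformamide | CN(C)C=O | starting material
3 | (2,4,6-trihydroxy-1,3-phenylene)bis(N,N-dimethylmethaniminium) dichloride | C[N+](C)=Cc1c(O)cc(O)c(C=[N+](C)C)c1O.[Cl-].[Cl-] | intermediate
4 | 2,4,6-trihydroxybenzene-1,3-dicarbaldehyde (2,4-diformylphloroglucinol) | O=Cc1c(O)cc(O)c(C=O)c1O | intermediate
5 | 3-methylbutanal (isovaleraldehyde) | CC(C)CC=O | starting material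
6 | 2,4,6-trihydroxy-5-(1-hydroxy-3-methylbutyl)benzene-1,3-dicarbaldehyde (racemic) | CC(C)CC(O)c1c(O)c(C=O)c(O)c(C=O)c1O | intermediate
7 | 2,4-dihydroxy-5-(3-methylbutylidene)-6-oxocyclohexa-1,3-diene-1,3-dicarbaldehyde | CC(C)CC=C1C(=O)C(C=O)=C(O)C(C=O)=C1O | intermediate
8 | 2,4,6-trihydroxy-5-[(1E)-3-methylbut-1-en-1-yl]benzene-1,3-dicarbaldehyde | CC(C)/C=C/c1c(O)c(C=O)c(O)c(C=O)c1O | intermediate
9 | 3-methylbutanoyl chloride (isovaleryl chloride) | CC(C)CC(Cl)=O | starting material
10 | 3-methyl-1-(2,4,6-trihydroxyphenyl)butan-1-one (phloroisovalerophenone) | CC(C)CC(=O)c1c(O)cc(O)cc1O | intermediate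
11 | paraformaldehyde (formaldehyde) | C=O | starting material
12 | 1-[2,4,6-trihydroxy-3-(hydroxymethyl)phenyl]-3-methylbutan-1-one | CC(C)CC(=O)c1c(O)cc(O)c(CO)c1O | intermediate
13 | 3,5-dihydroxy-4-(3-methylbutanoyl)-6-methylidenecyclohexa-2,4-dien-1-one | CC(C)CC(=O)C1=C(O)C(=C)C(=O)C=C1O | intermediate
14 | 5-[(2R,3S)-5,7-dihydroxy-6-(3-methylbutanoyl)-3-(propan-2-yl)-3,4-dihydro-2H-chromen-2-yl]-2,4,6-trihydroxybenzene-1,3-dicarbaldehyde | CC(C)CC(=O)c1c(O)cc2c(c1O)C[C@@H](C(C)C)[C@H](c1c(O)c(C=O)c(O)c(C=O)c1O)O2 | target

**Step count**
Total steps: 4. Longest linear sequence: 3 (1 → 4 → 8 → 14).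

**Steps most likely to fail, with fallbacks**

Step 4 (highest risk). The free ring carbon of 10, 12 and 14 is itself a good nucleophile, so 13 can be lost to methylene-bridged dimers, or 14 can be hydroxymethylated a second time. Closure through the oxygen ortho to the acyl group (8-acyl isomer) and the level of enantioselectivity are also unproven. The fallback sets out from 10 and blocks the spare ring carbon with iodine. NIS (1.0 equiv) in MeCN at −20 °C gives 1-(2,4,6-trihydroxy-3-iodophenyl)-3-methylbutan-1-one F1. F1, 8 and paraformaldehyde under the same chiral acid then give 5-[(2R,3S)-5,7-dihydroxy-8-iodo-6-(3-methylbutanoyl)-3-(propan-2-yl)-3,4-dihydro-2H-chromen-2-yl]-2,4,6-trihydroxybenzene-1,3-dicarbaldehyde F2, in which neither dimerisation through carbon nor a second hydroxymethylation is possible. Protodeiodination with NaI and ascorbic acid in aqueous AcOH at 40 °C (the reverse of the iodination, which leaves C-2 and C-3 alone) comes back to the route at 14.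

Step 2. The o-quinone methide 7 and the styrene 8 coexist, and their cycloaddition to a dimer competes with the hydrogen shift; 7 can also be arylated by 4. The fallback sets out from 4 and separates trapping from release. Condensation with 5 in the presence of sodium p-toluenesulfinate and formic acid (EtOH–H2O, rt) captures the o-quinone methide as it forms, giving crystalline 2,4,6-trihydroxy-5-[3-methyl-1-(4-methylbenzenesulfonyl)butyl]benzene-1,3-dicarbaldehyde F3. Treating F3 with DBU (3 equiv) in CH2Cl2 at 0.01 M and 0 °C causes 1,4-elimination of sulfinate and γ-deprotonation to the anion of the (E)-styrene. Acidification comes back to the route at 8.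

Step 3. The acylation is well precedented but can give O-acyl and diacyl products that are tedious to separate from aluminium residues. The fallback sets out from 1 and uses a Houben–Hoesch reaction with 3-methylbutanenitrile (ZnCl2, HCl gas, Et2O, 0 °C). It stops at the mono-adduct because 3-methyl-1-(2,4,6-trihydroxyphenyl)butan-1-iminium chloride F4 precipitates and is deactivated. Hydrolysis of F4 in hot water comes back to the route at 10.

**Further compounds**
F1 | step 4 | 1-(2,4,6-trihydroxy-3-iodophenyl)-3-methylbutan-1-one | CC(C)CC(=O)c1c(O)cc(O)c(I)c1O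
F2 | step 4 | 5-[(2R,3S)-5,7-dihydroxy-8-iodo-6-(3-methylbutanoyl)-3-(propan-2-yl)-3,4-dihydro-2H-chromen-2-yl]-2,4,6-trihydroxybenzene-1,3-dicarbaldehyde | CC(C)CC(=O)c1c(O)c(I)c2c(c1O)C[C@@H](C(C)C)[C@H](c1c(O)c(C=O)c(O)c(C=O)c1O)O2
F3 | step 2 | 2,4,6-trihydroxy-5-[3-methyl-1-(4-methylbenzenesulfonyl)butyl]benzene-1,3-dicarbaldehyde (racemic) | CC(C)CC(c1c(O)c(C=O)c(O)c(C=O)c1O)S(=O)(=O)c1ccc(C)cc1
F4 | step 3 | 3-methyl-1-(2,4,6-trihydroxyphenyl)butan-1-iminium chloride | CC(C)CC(=[NH2+])c1c(O)cc(O)cc1O.[Cl-]
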